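**Plan**

- Retrosynthesis cuts, in order: the aryl–vinyl C–C bond at C6 (Stille coupling), the two C–H bonds at C2 and C3 (back to a C2=C3 benzodioxine acid), the C2–C3 bond of the dioxane ring B (key step), then the O4–CH2–aryl bond (Mitsunobu) and the O1–allyl bond.
- Forward: ring A (a bromoguaiacol core) is O-allylated, Baeyer–Villiger-oxidized and O-benzylated with ring C; ring B is then closed by C2–C3 bond formation; the C6 side chain is attached last and the silyl groups are removed.
- Enabling feature: C3 is a benzylic ether carbon between O4 and ring C, whose para-oxygen makes it a latent para-quinone methide (hydride-donor site). C2 is alpha to O1 and carries the carbon that can sit at the aldehyde level (enamine donor). O1 and O4 are ortho on ring A, so the two ends are held for six-ring closure.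
- Stereochemistry: both centers are set together by a carboxyl-directed asymmetric syn-hydrogenation of C2=C3 (cis from syn addition, absolute sense from the chiral Ru diphosphine complex); the later steps do not touch either center.
- Helpers removed after use: aldehyde/acid level of the C2 substituent, C2=C3 unsaturation, Br at C6, TBS groups on ring C.

Key step: step 7

Remark: the SMILES given corresponds to the cis isomer (aryl at C3 and hydroxymethyl at C2 on the same face of ring B; C2 R, C3 S), and the route is designed for that isomer.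

Labels: atoms follow the 1,4-benzodioxine numbering of the target (O1–C2(CH2OH)–C3(aryl)–O4, side chain at C6, OMe at C8). Ring A is the benzo ring, ring B the dioxane ring, ring C the pendant aryl. Ar = 3,4-bis(tert-butyldimethylsilyloxy)-5-methoxyphenyl; TBS = tert-butyldimethylsilyl.

**Route**

Step 1
Reactants: 1 5-bromo-2-hydroxy-3-methoxybenzaldehyde; 2 allyl bromide
Product: 3 2-(allyloxy)-5-bromo-3-methoxybenzaldehyde
Conditions: K2CO3, DMF, 50 °C
Reagents that add atoms: none
Why: Williamson ether synthesis on the only phenol of 1 places the allyl group on the oxygen that becomes O1 (next to OMe, para to Br).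

Step 2
Reactants: 3 2-(allyloxy)-5-bromo-3-methoxybenzaldehyde
Product: 5 2-(allyloxy)-5-bromo-3-methoxyphenol, via aryl formate 4 (not isolated)
Conditions: mCPBA, CH2Cl2, 0 °C to rt; then K2CO3 (cat.), MeOH, rt
Reagents that add atoms: mCPBA (3-chloroperoxybenzoic acid), OOC(=O)c1cccc(Cl)c1
Why: Baeyer–Villiger oxidation of the electron-rich ortho-alkoxybenzaldehyde (aryl migration) and formate methanolysis should unmask the phenol that becomes O4 without any regiochemical ambiguity.

Step 3
Reactants: 6 3,4-dihydroxy-5-methoxybenzaldehyde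
Product: 7 3,4-bis(tert-butyldimethylsilyloxy)-5-methoxybenzaldehyde
Conditions: TBSCl, imidazole, DMF, rt
Reagents that add atoms: TBSCl (tert-butyldimethylsilyl chloride), CC(C)(C)[Si](C)(C)Cl
Why: Silylation of both phenols masks the catechol of ring C against the later oxidant while keeping the para-oxygen a pi-donor, and the groups can be removed by fluoride under near-neutral conditions.

Step 4
Reactants: 7 3,4-bis(tert-butyldimethylsilyloxy)-5-methoxybenzaldehyde
Product: 8 [3,4-bis(tert-butyldimethylsilyloxy)-5-methoxyphenyl]methanol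
Conditions: NaBH4, THF/EtOH, 0 °C
Reagents that add atoms: none
Why: Borohydride reduction of the aryl aldehyde should give the benzylic alcohol needed for etherification.

Step 5
Reactants: 5 2-(allyloxy)-5-bromo-3-methoxyphenol; 8 [3,4-bis(tert-butyldimethylsilyloxy)-5-methoxyphenyl]methanol
Product: 9 2-(allyloxy)-5-bromo-1-(Ar-methoxy)-3-methoxybenzene
Conditions: PPh3, DIAD, THF, 0 °C to rt
Reagents that add atoms: none
Why: Mitsunobu etherification of the phenol with the primary benzylic alcohol should form the O4–CH2–Ar bond under neutral conditions that spare the aryl silyl ethers.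

Step 6
Reactants: 9 2-(allyloxy)-5-bromo-1-(Ar-methoxy)-3-methoxybenzene
Product: 11 2-[4-bromo-2-(Ar-methoxy)-6-methoxyphenoxy]acetaldehyde, via diol 10 (not isolated)
Conditions: OsO4 (2 mol%), NaIO4, 2,6-lutidine, dioxane/H2O, rt
Reagents that add atoms: OsO4 (osmium tetroxide), O=[Os](=O)(=O)=O; NaIO4 (sodium periodate), [Na+].[O-]I(=O)(=O)=O
Why: Lemieux–Johnson oxidation (dihydroxylation then periodate cleavage) should turn the allyl ether into the aryloxyacetaldehyde, which puts the future C2 substituent at the aldehyde level needed for enamine activation.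

Step 7
Reactants: 11 2-[4-bromo-2-(Ar-methoxy)-6-methoxyphenoxy]acetaldehyde
Product: 14 6-bromo-3-Ar-8-methoxy-1,4-benzodioxine-2-carbaldehyde, via oxocarbenium salt 12 (not isolated), via saturated aldehyde 13 (not isolated)
Conditions: DDQ (1.1 equiv), LiClO4, 4 Å MS, ClCH2CH2Cl (0.02 M), 0 °C; then (S)-α,α-diphenylprolinol trimethylsilyl ether (20 mol%), rt; then DDQ (1.2 equiv), rt
Reagents that add atoms: none
Why: Proposed new method: DDQ abstracts hydride from the only activated methylene, the O4-benzylic CH2 (future C3) flanked by the aryl ether oxygen O4 and ring C with its para-silyloxy group (a latent para-quinone methide), giving oxocarbenium salt 12; the secondary amine then turns the pendant CHO into an enamine whose carbon C2 (alpha to O1) adds to C3, and a second equivalent of DDQ removes hydride from the tertiary C3–H of the enamine of 13 to leave the C2=C3 enal 14. The closest known reaction types are the DDQ-mediated cross-dehydrogenative coupling of benzylic ethers with aldehydes under enamine catalysis, the DDQ-induced oxidative cyclization of benzylic ethers onto tethered enol nucleophiles, and the amine/DDQ dehydrogenation of aldehydes to enals. Ring B closes in a 6-(enolexo)-endo-trig mode, the enamine carbon C2 attacking the endocyclic O4=C3 cation. No stereocenter remains in 14 (the two formed in 13 are erased by the second oxidation), so no stereocontrol is asked of this step and either antipode of the amine serves. The step needs site selectivity in the hydride abstraction, secured by the electron-rich ring C and O4 against the carbonyl-deactivated OCH2CHO methylene, and ring closure over oligomerization, secured by the ortho placement of O1 and O4 on ring A and by dilution. The push–pull enal 14 has no further abstractable hydride, which should stop the oxidation at this stage.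

Step 8
Reactants: 14 6-bromo-3-Ar-8-methoxy-1,4-benzodioxine-2-carbaldehyde
Product: 15 6-bromo-3-Ar-8-methoxy-1,4-benzodioxine-2-carboxylic acid
Conditions: NaClO2, NaH2PO4, 2-methyl-2-butene, t-BuOH/H2O, rt
Reagents that add atoms: NaClO2 (sodium chlorite), [Na+].[O-]Cl=O
Why: Pinnick oxidation should convert the enal into the acid that directs the hydrogenation, with the alkene scavenger protecting the enol ether and the aryl rings from hypochlorous acid.

Step 9
Reactants: 15 6-bromo-3-Ar-8-methoxy-1,4-benzodioxine-2-carboxylic acid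
Product: 16 (2S,3S)-6-bromo-3-Ar-8-methoxy-2,3-dihydro-1,4-benzodioxine-2-carboxylic acid (cis)
Conditions: H2 (50 bar), Ru(OAc)2[H8-BINAP] (2 mol%, ligand antipode fixed by a test run), MeOH, 40 °C
Reagents that add atoms: none
Why: Carboxyl-directed asymmetric hydrogenation of a tetrasubstituted α,β-unsaturated acid: the Ru-bound carboxylate should deliver both hydrogens to one face of C2=C3 (syn addition), so the aryl and carboxyl groups end up cis, and the chiral diphosphine selects the face that gives C2 S and C3 S.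

Step 10
Reactants: 16 (2S,3S)-6-bromo-3-Ar-8-methoxy-2,3-dihydro-1,4-benzodioxine-2-carboxylic acid
Product: 17 [(2R,3S)-6-bromo-3-Ar-8-methoxy-2,3-dihydro-1,4-benzodioxin-2-yl]methanol (cis)
Conditions: BH3·SMe2, THF, 0 °C to rt
Reagents that add atoms: none
Why: Borane reduction of the carboxylic acid should give the primary alcohol without enolization, so both stereocenters are retained (the C2 descriptor changes from S to R only because the priorities change).

Step 11
Reactants: 17 [(2R,3S)-6-bromo-3-Ar-8-methoxy-2,3-dihydro-1,4-benzodioxin-2-yl]methanol; 18 (E)-3-(tributylstannyl)prop-2-en-1-ol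
Product: 19 (E)-3-[(2R,3S)-3-Ar-2-(hydroxymethyl)-8-methoxy-2,3-dihydro-1,4-benzodioxin-6-yl]prop-2-en-1-ol
Conditions: Pd(PPh3)4 (5 mol%), toluene, 100 °C
Reagents that add atoms: none
Why: Stille coupling of the C6 aryl bromide with the (E)-alkenylstannane should install the allylic alcohol side chain with retention of alkene geometry under base-free conditions that leave the silyl ethers and the cis ring intact.

Step 12
Reactants: 19 (E)-3-[(2R,3S)-3-Ar-2-(hydroxymethyl)-8-methoxy-2,3-dihydro-1,4-benzodioxin-6-yl]prop-2-en-1-ol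
Product: 20 (E)-3-[(2R,3S)-3-(3,4-dihydroxy-5-methoxyphenyl)-2-(hydroxymethyl)-8-methoxy-2,3-dihydro-1,4-benzodioxin-6-yl]prop-2-en-1-ol (CNP0174261.1)
Conditions: TBAF, AcOH (1:1), THF, 0 °C
Reagents that add atoms: none
Why: Fluoride desilylation buffered with acetic acid should free both phenols while keeping the para-phenol protonated, so that the C3–O4 benzylic ether cannot open through a quinone methide and the cis configuration is kept.

**Compound list**

1 | 5-bromo-2-hydroxy-3-methoxybenzaldehyde | COc1cc(Br)cc(C=O)c1O | starting material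
2 | allyl bromide | C=CCBr | starting material
3 | 2-(allyloxy)-5-bromo-3-methoxybenzaldehyde | COc1cc(Br)cc(C=O)c1OCC=C | intermediate
4 | 2-(allyloxy)-5-bromo-3-methoxyphenyl formate | COc1cc(Br)cc(OC=O)c1OCC=C | intermediate
5 | 2-(allyloxy)-5-bromo-3-methoxyphenol | COc1cc(Br)cc(O)c1OCC=C | intermediate
6 | 3,4-dihydroxy-5-methoxybenzaldehyde | COc1cc(C=O)cc(O)c1O | starting material
7 | 3,4-bis(tert-butyldimethylsilyloxy)-5-methoxybenzaldehyde | COc1cc(C=O)cc(O[Si](C)(C)C(C)(C)C)c1O[Si](C)(C)C(C)(C)C | intermediate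
8 | [3,4-bis(tert-butyldimethylsilyloxy)-5-methoxyphenyl]methanol | COc1cc(CO)cc(O[Si](C)(C)C(C)(C)C)c1O[Si](C)(C)C(C)(C)C | intermediate
9 | 2-(allyloxy)-5-bromo-1-{[3,4-bis(tert-butyldimethylsilyloxy)-5-methoxyphenyl]methoxy}-3-methoxybenzene | COc1cc(Br)cc(OCc2cc(OC)c(O[Si](C)(C)C(C)(C)C)c(O[Si](C)(C)C(C)(C)C)c2)c1OCC=C | intermediate
10 | 3-[4-bromo-2-{[3,4-bis(tert-butyldimethylsilyloxy)-5-methoxyphenyl]methoxy}-6-methoxyphenoxy]propane-1,2-diol | COc1cc(Br)cc(OCc2cc(OC)c(O[Si](C)(C)C(C)(C)C)c(O[Si](C)(C)C(C)(C)C)c2)c1OCC(O)CO | intermediate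
11 | 2-[4-bromo-2-{[3,4-bis(tert-butyldimethylsilyloxy)-5-methoxyphenyl]methoxy}-6-methoxyphenoxy]acetaldehyde | COc1cc(Br)cc(OCc2cc(OC)c(O[Si](C)(C)C(C)(C)C)c(O[Si](C)(C)C(C)(C)C)c2)c1OCC=O | intermediate
12 | [5-bromo-3-methoxy-2-(2-oxoethoxy)phenoxy][3,4-bis(tert-butyldimethylsilyloxy)-5-methoxyphenyl]methylium 2,3-dichloro-5,6-dicyano-4-hydroxyphenolate | COc1cc(Br)cc(O[CH+]c2cc(OC)c(O[Si](C)(C)C(C)(C)C)c(O[Si](C)(C)C(C)(C)C)c2)c1OCC=O.[O-]c1c(Cl)c(Cl)c(O)c(C#N)c1C#N | intermediate
13 | 6-bromo-3-[3,4-bis(tert-butyldimethylsilyloxy)-5-methoxyphenyl]-8-methoxy-2,3-dihydro-1,4-benzodioxine-2-carbaldehyde (racemic, both diastereomers) | COc1cc(C2Oc3cc(Br)cc(OC)c3OC2C=O)cc(O[Si](C)(C)C(C)(C)C)c1O[Si](C)(C)C(C)(C)C | intermediate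
14 | 6-bromo-3-[3,4-bis(tert-butyldimethylsilyloxy)-5-methoxyphenyl]-8-methoxy-1,4-benzodioxine-2-carbaldehyde | COc1cc(C2=C(C=O)Oc3c(OC)cc(Br)cc3O2)cc(O[Si](C)(C)C(C)(C)C)c1O[Si](C)(C)C(C)(C)C | intermediate
15 | 6-bromo-3-[3,4-bis(tert-butyldimethylsilyloxy)-5-methoxyphenyl]-8-methoxy-1,4-benzodioxine-2-carboxylic acid | COc1cc(C2=C(C(=O)O)Oc3c(OC)cc(Br)cc3O2)cc(O[Si](C)(C)C(C)(C)C)c1O[Si](C)(C)C(C)(C)C | intermediate
16 | (2S,3S)-6-bromo-3-[3,4-bis(tert-butyldimethylsilyloxy)-5-methoxyphenyl]-8-methoxy-2,3-dihydro-1,4-benzodioxine-2-carboxylic acid | COc1cc([C@@H]2Oc3cc(Br)cc(OC)c3O[C@@H]2C(=O)O)cc(O[Si](C)(C)C(C)(C)C)c1O[Si](C)(C)C(C)(C)C | intermediate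
17 | [(2R,3S)-6-bromo-3-[3,4-bis(tert-butyldimethylsilyloxy)-5-methoxyphenyl]-8-methoxy-2,3-dihydro-1,4-benzodioxin-2-yl]methanol | COc1cc([C@@H]2Oc3cc(Br)cc(OC)c3O[C@@H]2CO)cc(O[Si](C)(C)C(C)(C)C)c1O[Si](C)(C)C(C)(C)C | intermediate
18 | (E)-3-(tributylstannyl)prop-2-en-1-ol | CCCC[Sn](CCCC)(CCCC)/C=C/CO | starting material
19 | (E)-3-[(2R,3S)-3-[3,4-bis(tert-butyldimethylsilyloxy)-5-methoxyphenyl]-2-(hydroxymethyl)-8-methoxy-2,3-dihydro-1,4-benzodioxin-6-yl]prop-2-en-1-ol | COc1cc([C@@H]2Oc3cc(/C=C/CO)cc(OC)c3O[C@@H]2CO)cc(O[Si](C)(C)C(C)(C)C)c1O[Si](C)(C)C(C)(C)C | intermediate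
20 | (E)-3-[(2R,3S)-3-(3,4-dihydroxy-5-methoxyphenyl)-2-(hydroxymethyl)-8-methoxy-2,3-dihydro-1,4-benzodioxin-6-yl]prop-2-en-1-ol | COc1cc([C@@H]2Oc3cc(/C=C/CO)cc(OC)c3O[C@@H]2CO)cc(O)c1O | target

**Step count and risks**

Total steps: 12. Longest linear sequence: 10 (steps 1, 2, 5 to 12); steps 3 and 4 prepare the ring C fragment in parallel.

Steps most likely to fail:

1. Step 7 (proposed new method). Hydride abstraction from the benzyl aryl ether may be too slow with the silyloxy-substituted ring C. The enamine may be consumed by the quinone before it cyclizes. The cyclized aldehyde may also open by beta-elimination of the O4 phenoxide. Fallback (known chemistry, ring B built through its C–O bonds): it sets out from 7 and 1 and comes back at 15. Aldehyde 7 is homologated with ethyl diazoacetate and catalytic SnCl2 (Roskamp reaction) to ethyl 3-Ar-3-oxopropanoate F1. This is brominated with NBS to ethyl 2-bromo-3-Ar-3-oxopropanoate F2, which O-alkylates phenol 1 (K2CO3, acetone) to ethyl 2-(4-bromo-2-formyl-6-methoxyphenoxy)-3-Ar-3-oxopropanoate F3. Baeyer–Villiger oxidation with mCPBA gives ethyl 2-[4-bromo-2-(formyloxy)-6-methoxyphenoxy]-3-Ar-3-oxopropanoate F4. Methanolysis frees the phenol, which closes onto the ketone to the hemiketal ethyl 6-bromo-3-hydroxy-3-Ar-8-methoxy-2,3-dihydro-1,4-benzodioxine-2-carboxylate F5. Dehydration (TsOH, toluene, 80 °C) gives ethyl 6-bromo-3-Ar-8-methoxy-1,4-benzodioxine-2-carboxylate F6, and Me3SnOH in 1,2-dichloroethane cleaves the ester to acid 15.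

2. Step 9. Hydrogen delivery to the tetrasubstituted, electron-rich enol ether double bond may be sluggish or poorly face-selective, and beta-elimination of an aryloxide from the metal alkyl may compete. Fallback: it sets out from 15 and comes back at 16. Acid 15 is hydrogenated with the achiral complex [Ir(cod)(PCy3)(py)]PF6 (H2, CH2Cl2), a directed syn addition that should give the racemic cis acid rac-6-bromo-3-Ar-8-methoxy-2,3-dihydro-1,4-benzodioxine-2-carboxylic acid F7. Crystallization with 1-phenylethylamine (whichever enantiomer gives the less soluble salt of the wanted acid) should give 1-phenylethylammonium (2S,3S)-6-bromo-3-Ar-8-methoxy-2,3-dihydro-1,4-benzodioxine-2-carboxylate F8, and acidification returns 16.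

3. Step 11. Oxidative addition into the electron-rich aryl bromide may be slow, letting protodestannylation and homocoupling of the stannane take over. Fallback: it sets out from 17 and comes back at 19. A Heck reaction of 17 with methyl acrylate (Pd(OAc)2, P(o-tol)3, NaOAc, DMF, 100 °C) should give methyl (E)-3-[(2R,3S)-3-Ar-2-(hydroxymethyl)-8-methoxy-2,3-dihydro-1,4-benzodioxin-6-yl]prop-2-enoate F9, and DIBAL-H (CH2Cl2, −78 °C) reduces the ester to 19.

**Further compounds**

F1 | step 7 | ethyl 3-[3,4-bis(tert-butyldimethylsilyloxy)-5-methoxyphenyl]-3-oxopropanoate | CCOC(=O)CC(=O)c1cc(OC)c(O[Si](C)(C)C(C)(C)C)c(O[Si](C)(C)C(C)(C)C)c1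
F2 | step 7 | ethyl 2-bromo-3-[3,4-bis(tert-butyldimethylsilyloxy)-5-methoxyphenyl]-3-oxopropanoate | CCOC(=O)C(Br)C(=O)c1cc(OC)c(O[Si](C)(C)C(C)(C)C)c(O[Si](C)(C)C(C)(C)C)c1
F3 | step 7 | ethyl 2-(4-bromo-2-formyl-6-methoxyphenoxy)-3-[3,4-bis(tert-butyldimethylsilyloxy)-5-methoxyphenyl]-3-oxopropanoate | CCOC(=O)C(Oc1c(OC)cc(Br)cc1C=O)C(=O)c1cc(OC)c(O[Si](C)(C)C(C)(C)C)c(O[Si](C)(C)C(C)(C)C)c1
F4 | step 7 | ethyl 2-[4-bromo-2-(formyloxy)-6-methoxyphenoxy]-3-[3,4-bis(tert-butyldimethylsilyloxy)-5-methoxyphenyl]-3-oxopropanoate | CCOC(=O)C(Oc1c(OC)cc(Br)cc1OC=O)C(=O)c1cc(OC)c(O[Si](C)(C)C(C)(C)C)c(O[Si](C)(C)C(C)(C)C)c1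
F5 | step 7 | ethyl 6-bromo-3-hydroxy-3-[3,4-bis(tert-butyldimethylsilyloxy)-5-methoxyphenyl]-8-methoxy-2,3-dihydro-1,4-benzodioxine-2-carboxylate | CCOC(=O)C1Oc2c(OC)cc(Br)cc2OC1(O)c1cc(OC)c(O[Si](C)(C)C(C)(C)C)c(O[Si](C)(C)C(C)(C)C)c1
F6 | step 7 | ethyl 6-bromo-3-[3,4-bis(tert-butyldimethylsilyloxy)-5-methoxyphenyl]-8-methoxy-1,4-benzodioxine-2-carboxylate | CCOC(=O)C1=C(c2cc(OC)c(O[Si](C)(C)C(C)(C)C)c(O[Si](C)(C)C(C)(C)C)c2)Oc2cc(Br)cc(OC)c2O1
F7 | step 9 | rac-cis-6-bromo-3-[3,4-bis(tert-butyldimethylsilyloxy)-5-methoxyphenyl]-8-methoxy-2,3-dihydro-1,4-benzodioxine-2-carboxylic acid (both enantiomers) | COc1cc([C@@H]2Oc3cc(Br)cc(OC)c3O[C@@H]2C(=O)O)cc(O[Si](C)(C)C(C)(C)C)c1O[Si](C)(C)C(C)(C)C.COc1cc([C@H]2Oc3cc(Br)cc(OC)c3O[C@H]2C(=O)O)cc(O[Si](C)(C)C(C)(C)C)c1O[Si](C)(C)C(C)(C)C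
F8 | step 9 | 1-phenylethylammonium (2S,3S)-6-bromo-3-[3,4-bis(tert-butyldimethylsilyloxy)-5-methoxyphenyl]-8-methoxy-2,3-dihydro-1,4-benzodioxine-2-carboxylate (one enantiomer of the amine; the SMILES omits its configuration) | COc1cc([C@@H]2Oc3cc(Br)cc(OC)c3O[C@@H]2C(=O)[O-])cc(O[Si](C)(C)C(C)(C)C)c1O[Si](C)(C)C(C)(C)C.CC([NH3+])c1ccccc1
F9 | step 11 | methyl (E)-3-[(2R,3S)-3-[3,4-bis(tert-butyldimethylsilyloxy)-5-methoxyphenyl]-2-(hydroxymethyl)-8-methoxy-2,3-dihydro-1,4-benzodioxin-6-yl]prop-2-enoate | COc1cc([C@@H]2Oc3cc(/C=C/C(=O)OC)cc(OC)c3O[C@@H]2CO)cc(O[Si](C)(C)C(C)(C)C)c1O[Si](C)(C)C(C)(C)C
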